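The earlier runs and the new flask are calculated for substances that don't exist; scatter was added.

E, the reagent, and Q, the substrate, stand at equal charges in the flasks midnight, summer and noon, 0.200 M against 0.20 M, and these flasks differ in reading time.

| flask | Q | E | G | remark | time |
|---|---|---|---|---|---|
| south-west | 0.20 M | 0.13 M | 0.040 M | run made earlier |  |
| north-west | 0.20 M | 0.30 M | 0.040 M | run made earlier |  |
| south-east | 0.30 M | 0.20 M | 0.040 M | run made earlier |  |
| midnight | 0.20 M | 0.200 M | 0.0400 M |  | 3.0 h |
| summer | 0.20 M | 0.200 M | 0.0400 M |  | 5.0 h |
| noon | 0.20 M | 0.200 M | 0.0400 M |  | 6.0 h |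

| run | time / h | J / % |
|---|---|---|
| south-west | 0.333 | 5.6 |
| south-west | 0.833 | 11.6 |
| south-west | 1.50 | 18.5 |
| south-west | 2.50 | 26.6 |
| south-west | 4.00 | 34.7 |
| north-west | 0.333 | 12.2 |
| north-west | 0.833 | 25.2 |
| north-west | 1.50 | 38.1 |
| north-west | 2.50 | 53.0 |
| north-west | 4.00 | 65.8 |
| south-east | 0.250 | 5.9 |
| south-east | 0.500 | 11.0 |
| south-east | 1.00 | 19.5 |
| south-east | 2.00 | 31.1 |
| south-east | 4.00 | 44.1 |

(standard deviation of a reading: 0.3 percentage points)

- a reading or a percentage of J counts all its forms, free or not

* which of the two there is more of at the end, midnight (J / X)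
* which of the two there is more of at the end, summer (J / X)
* which of the two there is more of at the end, noon (J / X)
* J at the end, in percent of the Q charged, midnight
* J at the end, in percent of the Q charged, summer
* J at the end, in percent of the Q charged, noon

Suppose each Q takes one E to give J at a rate k[Q][E]. Equal charges then stay equal, and the converted fraction f obeys f/(1−f) = t/τ, with τ = 1/(k c) and c the common charge. τ is the second-order half-life: at t = τ, f is one half, and the tail after it is slower than an exponential.

Each reading of the unequal runs, through the logarithmic form of the same law, yields a k, expressed here as τ at 0.200 M. The last readings give 4.15 h in south-west, 4.04 h in north-west and 3.99 h in south-east. Their mean, 4.06 h, is my reading, with the scatter of the runs in it, of the half-conversion time τ of these equal-charge flasks.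

Two extreme versions bracket it. The fast one keeps the early south-east reading, 3.87 h at 1.00 h, for the whole run, and the slow one keeps south-west's 4.15 h. For midnight they give 43.7% and 41.9%, and for noon 60.8% and 59.1%.

τ as read lengthens within south-east, so a real flask should sit between the versions, and noon's place is less sure, since it runs past the last reading. My own reckoning with τ gives 42.5% for midnight, 55.2% for summer and 59.6% for noon. X isn't among the readings, but the last-reading values of τ agree within 4.10% across south-west, north-west and south-east, whose E charges run from 0.13 M to 0.30 M, so I expect J to exceed X.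

The forecast holds that the “three runs fit a simple bimolecular law” and gives 42.5%, 55% and 59%, with J ahead in each flask, its noon value standing lower than my 59.6%.

The flasks give 42.7% for midnight, 55.0% for summer and 59.2% for noon, and noon holds 0.572% of X.

    Q + G → X (k = 0.190 L mol⁻¹ h⁻¹)
    Q + E → J (k = 1.30 L mol⁻¹ h⁻¹)
    G + E → D (k = 1.40 L mol⁻¹ h⁻¹)
    G + J ⇌ Z, settled at all times (K = 150 L mol⁻¹)

In summer, Q leaves by Q + E to J at 34 times its rate by Q + G to X just after the start, and at 5.00 h E leaves by that same step at 35 times its rate by G + E to D. At that time summer holds 44% of its Q and 41.0% of its E, each of its own charge. τ gave summer 55.2% against 55.0%. Read at 80 min, the same flask comes to 24.7% by τ, and it stands at 25.2%.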